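Every unit of D and Z charged stays on the books of this closed flask, with a G entered as two, so the entries always sum to 30.0 mM.

| flask | D | Z | remark | time |
|---|---|---|---|---|
| summer | 0.028 M | 10 mM | run made earlier |  |
| dawn | 0.044 M | 10 mM | run made earlier |  |
| flask | 0.020 M | 10.0 mM |  | 3.0 min |

| run | time / s | X / % | L / % |
|---|---|---|---|
| summer | 10.0 | 2.4 | 10.1 |
| summer | 12.0 | 3.0 | 10.9 |
| summer | 20.0 | 4.2 | 16.5 |
| summer | 30.0 | 6.4 | 18.8 |
| summer | 50.0 | 11.0 | 27.6 |
| summer | 80.0 | 13.2 | 35.2 |
| summer | 120 | 15.3 | 39.4 |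
| dawn | 10.0 | 2.2 | 9.1 |
| dawn | 12.0 | 4.5 | 11.3 |
| dawn | 20.0 | 6.0 | 19.4 |
| dawn | 30.0 | 6.7 | 21.3 |
| dawn | 50.0 | 9.3 | 31.1 |
| dawn | 80.0 | 13.0 | 33.0 |
| dawn | 120 | 16.4 | 38.4 |

(readings scatter by 1 percentage point)

- a species is counted by the D in it: one G counts as two
- steps that have been proposed: L <-> J; Z -> X; D <-> Z; 2 Z -> G; Z <-> Q; D -> L; Q -> E

1. share of X in X plus L at 0.60 s
2. share of X in X plus L at 3.0 min
3. which of X and L there is more of at 3.0 min

1. Opening entry. Z is the smaller charge and holds 33.3 % of the flask's books. We call this the opening share: Z charged over D and Z charged together.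

2. First withdrawals. Among the proposed steps, Z goes to X and D goes to L. If these two run at equal first-order speed, the share of X in X plus L (the initial selectivity) starts at the opening share. That equality is our assumption, and the readings test it weakly. At 10.0 s the summer run reads 19.2 % against an opening share of 26.3 %, and the dawn run reads 19.5 % against 18.5 %, each resting on a small X read with a scatter of 1 percentage point. So we book about 33.3 % for the flask at 0.60 s.

3. Later entries. At 120 s, X plus L reads 54.7 % in the summer run and 54.8 % in the dawn run. The remaining 45.3 % of the summer books lies outside these columns.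

4. Closing entry. The late shares read 28.0 % and 29.9 %, which lie closer together than the opening shares of the two runs. So we do not carry the opening share forward, and we book their mean, 28.9 %, for the flask at 3.0 min, which is less than 50 % and puts L ahead.

5. The forecast gave 29 % at 0.60 s, 30 % at 3.0 min and L ahead, reasoning that “D and Z seem to equilibrate within seconds and drain as one pool”. The flask gives 31.6 % at 0.60 s and 32.8 % at 3.0 min, with L at 39.0 % and X at 19.1 %.

    L ⇌ J (K = 0.580, k = 0.0160 s⁻¹)
    Z → X (k = 0.0140 s⁻¹)
    D ⇌ Z (K = 0.350, k = 0.0170 s⁻¹)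
    2 Z → G (k = 1.10 M⁻¹ s⁻¹)
    Z ⇌ Q (K = 27.0, k = 0.00230 s⁻¹)
    D → L (k = 0.0150 s⁻¹)
    Q → E (k = 0.0150 s⁻¹)

6. Z goes to X with 0.014 s⁻¹ and D goes to L with 0.015 s⁻¹, and the flask's opening share of 33.3 % stands 1.7 points above its early share. The neighbour flask with 0.0025 M of Z opens at 11.1 % and gives 10.7 % at 0.60 s.

The runs come from a simulation for substances that don't exist, and the scatter is random.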